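(The numbers are assumed; the flask was simulated.)

Equal amounts of two mirror-image substrates go into each flask, and a single-handed free catalyst with the reagent turns each into its own product; the flasks differ in temperature.

| flask | left-handed substrate | reagent | free catalyst | impurity | right-handed substrate | temperature | time |
|---|---|---|---|---|---|---|---|
| ochre | 0.21 M | 0.231 M | 12 mM | 2.6 mM | 0.21 M | 30 °C | 2.0 min |
| green | 0.21 M | 0.231 M | 12 mM | 2.6 mM | 0.21 M | 0 °C | 2.0 min |
| violet | 0.21 M | 0.231 M | 12 mM | 2.6 mM | 0.21 M | −30 °C | 2.0 min |

    reagent + free catalyst + right-handed substrate → free catalyst + right-handed product (k1 = 2.2 /M²/s, Ea1 = 40.0 kJ/mol)
    2 free catalyst → spent catalyst A (k2 = 3.9 /M/s, Ea2 = 35.0 kJ/mol)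
    free catalyst + impurity → spent catalyst B (k3 = 770 /M/s, Ea3 = 39.0 kJ/mol)
    reagent + free catalyst + left-handed substrate → free catalyst + left-handed product (k4 = 3.9 /M²/s, Ea4 = 37.0 kJ/mol)
    (constants at 0 °C)

- free catalyst is single-handed; left-handed substrate and right-handed substrate are mirror images of each other, charged as a racemate, each of them at the stated concentration
- a doubled species enters its step squared and goes two at a time
- constants are those at 0 °C; use the activation energies for any other temperature

* the best flask by share of left-handed product in all that became left-handed product or right-handed product; "all alike" if 1.5 percentage points covers them all (ochre / green / violet / all alike)
* share of left-handed product in all that became left-handed product or right-handed product, ochre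
* share of left-handed product in all that became left-handed product or right-handed product, green
* share of left-handed product in all that became left-handed product or right-handed product, violet

I follow one substrate molecule. A left-handed one is taken at a hazard of its step's constant times c(reagent) times c(free catalyst), and a right-handed one at its own constant times the same two concentrations. So at each fork the odds are the quotient of the constants, the selectivity factor, left-handed over right-handed: 1.56 in ochre, 1.77 in green and, scaling ochre's by step 4's speed-up and the gap in activation energy, 2.09 in violet. The first estimate of the share is s/(1+s): 60.9%, 63.9%, 67.6%.

But that holds at the start, and the left-handed substrate thins faster. Since the two hazards carry the same factors, integration gives a rule for a flask held at one temperature: the fraction of left-handed substrate left equals the fraction of right-handed substrate left raised to the power s. I need a clock, then.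

In green the impurity meets the catalyst within 0.108 s, far sooner than the pairing half-life of 10.7 s, so I start pairing from 9.40 mM. Integrating the falling catalyst with the reagent held at its charge gives a right-handed exponent of 0.149, hence a green share of 62.6%.

The objection is that the reagent gets used, so this clock runs fast. Yet half that clock gives 63.2%, so the doubt costs little. Another doubt is that ochre, the warm flask, may be eroded by more than my green figure. Green's erosion of 1.3 percentage points is smaller than the 6.7 points between violet and ochre at the start, and that gap is wider than the margin. I commit to violet, with ochre and violet a little under their starting shares.

The forecast says violet, with 59.5%, 62.9% and 67.1% for ochre, green and violet, on the ground: “The left-handed route has the lower activation energy”. The simulation gives 59.5%, 62.8% and 67.1%, with violet best.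

In ochre, half of the pairing's turnover up to the asked time is done by 2.82 s, sooner than the 0.158 min of the left-handed step, and at 2.00 min free catalyst stands at 1.89% with 80% of the right-handed substrate left. That fraction to the power s gives 70.6% of the left-handed substrate, and the flask holds 71%.

The neighbour is like ochre but with 0.92 M of reagent, and 38% of its right-handed substrate remains. The power s then gives 22.5% of the left-handed substrate and a share of 55.6%; computed, that flask holds 22% and a share of 55.7%.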